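(The numbers in the tables stem from a simulated flask for substances that don't exist; scatter was added.)

Count in mM of E spent per mM of G made, and these flasks read differently.

| setting | birch | ash | green | grey | blue | ochre |
|---|---|---|---|---|---|---|
| D | 32 mM | 32 mM | 32 mM | 32 mM | 32 mM | 32 mM |
| E | 17 mM | 38 mM | 25.6 mM | 25.6 mM | 25.6 mM | 25.6 mM |
| J | 32 mM | 32 mM | 32.0 mM | 32.0 mM | 32.0 mM | 32.0 mM |
| temperature | −20 °C | 5 °C | −15 °C | 25 °C | 5 °C |  |
| remark | run made earlier | run made earlier |  |  |  | at 25 °C until 30 h, from then on at −15 °C |
| time |  |  | 4.0 d | 4.0 d | 4.0 d | 4.0 d |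

birch run (percent of the D charged)

| time / d | G / % |
|---|---|
| 0.417 | 3 |
| 1.04 | 2 |
| 2.08 | 2 |
| 3.00 | 6 |

ash run (percent of the D charged)

| time / h | G / % |
|---|---|
| 8.00 | 15 |
| 15.0 | 23 |
| 20.0 | 28 |
| 25.0 | 31 |

(standard deviation of a reading: 1.5 percentage points)

- the flask with the highest amount of G, in percent of the D charged ("all alike" if they lie within 1.5 percentage points) (green / grey / blue / ochre / all alike)
- final G, as a percentage of the D charged, in green
- final G, as a percentage of the D charged, in grey
- final G, as a percentage of the D charged, in blue
- final G, as a percentage of the D charged, in ochre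



Two of us disagree about green, grey, blue and ochre. One reads the clock: each E makes one G, so [E] of 25.6 mM against [D] of 32 mM caps G at 80.0%. Ash already stands at 31% after 25.0 h at 5 °C, and a warmer flask runs further towards that cap in 4.0 d.

I read the bill. In ash the gains over the equal steps from 15.0 h to 25.0 h are 5 percentage points and 3 points, so each gain is 0.600 of the one before. Summing that series puts the plateau at 35.5%, a rough reading, given a scatter of 1.5 points on each point. I take the plateau to mean that the 38 mM of E charged is spent, which gives 11.4 mM of G from it. The other 26.6 mM went elsewhere, and J is the charged candidate. Dividing gives 3.35: this is the E price of G, the mM of E spent per mM of G made, the inverse of what the trade calls selectivity.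

With E as limiting reagent, 25.6 mM at that price buys G up to 23.9% of the D charged. I assume the price holds away from 5 °C; birch, with readings from 2% to 6%, cannot test it. The gap to the ash plateau halves every 6.78 h, and 4.0 d is far longer, so I put blue, grey and ochre level near that ceiling and rank none of them.

The clock view keeps one region, the cold. Birch's last reading, scaled by E charge and time to green with no allowance for green's warmer bath, gives 12.0%, lower than the ceiling, so I expect green to be still on the clock at 4.0 d.

The forecast, the clock view's number, has grey highest, with green 14%, grey 70%, blue 46% and ochre 56%, holding: “E is therefore assumed to be consumed 1:1, which caps G at 80%”.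

The flasks end with green 15.7%, grey 19.0%, blue 22.5% and ochre 19.5%, so blue holds the most. Grey, blue and ochre stand under my ceiling of 23.9%, with [E] at 0%, 0.17% and 0% of its charge, but they spread over 3.5 points, more than the margin, and I had not ranked them. Green, with 36% of its E left, stands lower than the ceiling, on the clock.

    D + E → G (k = 0.0810 M⁻¹ min⁻¹, Ea = 60.0 kJ mol⁻¹)
    J + E → L (k = 0.340 M⁻¹ min⁻¹, Ea = 68.0 kJ mol⁻¹)
    G → Z (k = 7.00 × 10⁻⁶ min⁻¹, Ea = 104 kJ mol⁻¹)
    (constants at 25 °C)

Ochre, with [E] at 0%, paid an E price of 4.10, counted on the G standing at the end, against the rough ash reading of 3.35. Carry ochre's price to a neighbouring flask, ochre charged with 15 mM of E: the ceiling comes to 11.4% of the D charged. That flask ends with [E] at 0% and G at 10.2% of the D charged.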